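**Retrosynthetic overview**
- The target comes from anisoylation of the secondary allylic alcohol of a dauc-8-ene-5,10-diol (azulene C3a/C8); that carbinol comes from chelation-controlled reduction of the corresponding enone.
- Five-membered ring: carbonyl-ene closure of the farnesane C6–C10 bond (azulene C3a–C3) onto a cycloheptenone ketone.
- Seven-membered ring: Mukaiyama-aldol closure of the farnesane C1–C7 bond (azulene C8–C8a). Both rings close in one flask from an open-chain 6-silyloxy-(2Z)-farnesal, seven-ring first, then five-ring, at the same bonds and in the same order as the farnesyl → daucyl cation pathway.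
- The 6-silyloxyfarnesal comes from 1,4-hydrosilylation of a 6-oxo-7(14)-ene farnesal, assembled by Nozaki–Hiyama–Kishi union of a neryl acetate-derived C6 aldehyde with a sulcatone-derived vinyl triflate.

Assumption: the antipode of the chiral acid catalyst in step 6 is the one that a screen shows to direct C–C bond formation to the Si face of the aldehyde carbon; open-chain compounds carry farnesane numbering, bicyclic ones azulene numbering.

**Step 1**
Reactants: 1 6-methylhept-5-en-2-one (sulcatone)
Product: 2 6-methylhepta-1,5-dien-2-yl trifluoromethanesulfonate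
Conditions: LDA, THF, −78 °C; then PhNTf2, −78 → 0 °C
Reagents that add atoms: N-phenylbis(trifluoromethanesulfonimide), O=S(=O)(N(c1ccccc1)S(=O)(=O)C(F)(F)F)C(F)(F)F
Why: Kinetic deprotonation of the methyl ketone at CH3 and O-sulfonylation of the terminal lithium enolate (enol triflate formation) give the 2-triflyloxy-1-alkene; no stereocentre is formed.

**Step 2**
Reactants: 3 neryl acetate
Product: 4 (2Z)-3-methyl-6-oxohex-2-en-1-yl acetate
Conditions: O3 (1.0 equiv), CH2Cl2–pyridine, −78 °C; then Me2S
Reagents that add atoms: ozone, [O-][O+]=O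
Why: Reductive ozonolysis is selective for the electron-rich distal trisubstituted alkene over the acetoxymethyl-deactivated 2,3-alkene, so acetone is cut off and the (Z)-allylic acetate stays intact; no stereocentre is formed.

**Step 3**
Reactants: 2 6-methylhepta-1,5-dien-2-yl trifluoromethanesulfonate; 4 (2Z)-3-methyl-6-oxohex-2-en-1-yl acetate
Product: 6 (2Z)-3,11-dimethyl-7-methylidenedodeca-2,10-diene-1,6-diol (racemic at C6), via hydroxy acetate 5 (not isolated)
Conditions: CrCl2 (4 equiv), NiCl2 (2 mol %), DMF, rt; aqueous work-up; then K2CO3 (cat.), MeOH, rt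
Reagents that add atoms: none
Why: Nozaki–Hiyama–Kishi coupling adds the alkenylchromium species from 2 to the aldehyde only (the ester is tolerated) and mild methanolysis then frees the primary alcohol; the new carbinol carbon is racemic and is oxidised away in step 4.

**Step 4**
Reactants: 6 (2Z)-3,11-dimethyl-7-methylidenedodeca-2,10-diene-1,6-diol
Product: 7 (2Z)-3,11-dimethyl-7-methylidene-6-oxododeca-2,10-dienal
Conditions: Dess–Martin periodinane (2.5 equiv), CH2Cl2, 0 °C → rt
Reagents that add atoms: none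
Why: Dess–Martin oxidation converts both alcohols under near-neutral conditions to the α-methylene ketone and the (Z)-enal without Z→E isomerisation; no stereocentre remains.

**Step 5**
Reactants: 7 (2Z)-3,11-dimethyl-7-methylidene-6-oxododeca-2,10-dienal
Product: 8 (2Z,6E)-3,7,11-trimethyl-6-[(triethylsilyl)oxy]dodeca-2,6,10-trienal
Conditions: RhCl(PPh3)3 (1 mol %), Et3SiH (1.05 equiv), toluene, 0 °C → rt
Reagents that add atoms: triethylsilane, CC[SiH](CC)CC
Why: Rh-catalysed 1,4-hydrosilylation is fastest at the unhindered terminal vinyl ketone (the β,β-disubstituted enal reacts far more slowly) and, via the s-cis enone, puts H on the methylene carbon and Si on oxygen, giving the regio- and geometry-defined (6E) enol silane with the new methyl cis to OSi.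

**Step 6**
Reactants: 8 (2Z,6E)-3,7,11-trimethyl-6-[(triethylsilyl)oxy]dodeca-2,6,10-trienal
Product: 11 (3R,3aS,8R,8aR)-6,8a-dimethyl-3-(prop-1-en-2-yl)-1,2,3,3a,4,5,8,8a-octahydroazulene-3a,8-diol, via cycloheptenone silyl ether 9 (not isolated), via bicyclic silyl ether 10 (not isolated)
Conditions: chiral imidodiphosphorimidate (IDPi) acid (2 mol %), CH2Cl2 (0.01 M), −60 °C; then Me2AlCl (2.5 equiv), −78 → 0 °C; then TBAF, THF, 0 °C
Reagents that add atoms: none
Why: Proposed new method: the silylated chiral acid turns the (Z)-enal into a silyloxy-allyl cation paired with the confined chiral anion, and the tetrasubstituted enol silane closes the seven-membered ring on it (7-enolendo-exo-trig Mukaiyama aldol through an open, antiperiplanar, chair-like transition state with the s-trans enal oxygen pseudo-equatorial, so the new C–O bond is cis to the pseudo-axial homoprenyl chain of the (6E)-enol silane and Si-face attack gives (2R,3R) in 9); Me2AlCl then makes the regenerated ketone a hydroxy-carbenium centre that the side-chain alkene attacks from the face of its own tether (cis ring fusion, OH cis to the angular methyl) with concerted transfer of an allylic hydrogen to oxygen (type-I carbonyl-ene, isopropenyl cis to OH), and fluoride removes the silyl group; the closest known reactions are chiral-anion/silylium-catalysed intermolecular Mukaiyama aldol additions of enol silanes to aldehydes and alkylaluminium-halide-promoted type-I carbonyl-ene cyclisations of δ,ε-unsaturated carbonyl compounds to cis-2-isopropenylcyclopentanols.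

**Step 7**
Reactants: 11 (3R,3aS,8R,8aR)-6,8a-dimethyl-3-(prop-1-en-2-yl)-1,2,3,3a,4,5,8,8a-octahydroazulene-3a,8-diol
Product: 12 (3R,3aS,8aS)-3a-hydroxy-6,8a-dimethyl-3-(prop-1-en-2-yl)-2,3,3a,4,5,8a-hexahydroazulen-8(1H)-one
Conditions: Dess–Martin periodinane (1.3 equiv), CH2Cl2, 0 °C → rt
Reagents that add atoms: none
Why: Dess–Martin oxidation of the secondary allylic alcohol (the tertiary alcohol cannot react) gives the enone and erases the C8 centre, so any C8 epimer from step 6 converges here while C3, C3a and C8a are untouched.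

**Step 8**
Reactants: 12 (3R,3aS,8aS)-3a-hydroxy-6,8a-dimethyl-3-(prop-1-en-2-yl)-2,3,3a,4,5,8a-hexahydroazulen-8(1H)-one
Product: 13 (3R,3aS,8aS)-3a-hydroxy-6,8a-dimethyl-3-(propan-2-yl)-2,3,3a,4,5,8a-hexahydroazulen-8(1H)-one
Conditions: H2 (1 atm), RhCl(PPh3)3 (5 mol %), benzene, rt
Reagents that add atoms: none
Why: Homogeneous hydrogenation with Wilkinson's catalyst reduces the 1,1-disubstituted isopropenyl alkene and leaves the trisubstituted enone alkene alone (the carvone → carvotanacetone selectivity); no stereocentre is formed or changed.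

**Step 9**
Reactants: 13 (3R,3aS,8aS)-3a-hydroxy-6,8a-dimethyl-3-(propan-2-yl)-2,3,3a,4,5,8a-hexahydroazulen-8(1H)-one
Product: 14 (3R,3aS,8S,8aR)-6,8a-dimethyl-3-(propan-2-yl)-1,2,3,3a,4,5,8,8a-octahydroazulene-3a,8-diol
Conditions: Et2BOMe (1.2 equiv), THF–MeOH 4:1, rt → −78 °C; NaBH4, −78 °C; then MeOH co-evaporation
Reagents that add atoms: none
Why: Narasaka–Prasad reduction: the tertiary alcohol and the ketone are held in a six-membered boron chelate and external hydride adds 1,2 to the face anti to the angular methyl, the only face that keeps the chelate, giving the cis-1,3-diol, i.e. (8S).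

**Step 10**
Reactants: 14 (3R,3aS,8S,8aR)-6,8a-dimethyl-3-(propan-2-yl)-1,2,3,3a,4,5,8,8a-octahydroazulene-3a,8-diol; 15 4-methoxybenzoyl chloride
Product: 16 [(3R,3aS,8S,8aR)-3a-hydroxy-6,8a-dimethyl-3-(propan-2-yl)-1,2,3,3a,4,5,8,8a-octahydroazulen-8-yl] 4-methoxybenzoate (CNP0158828.1)
Conditions: Et3N (2 equiv), DMAP (0.2 equiv), CH2Cl2, 0 °C → rt
Reagents that add atoms: none
Why: DMAP-catalysed acylation (nucleophilic catalysis) esterifies the secondary allylic alcohol with retention at C8 while the tertiary alcohol is too hindered to react.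

**Compound list**
1 | 6-methylhept-5-en-2-one (sulcatone) | CC(=O)CCC=C(C)C | starting material
2 | 6-methylhepta-1,5-dien-2-yl trifluoromethanesulfonate | C=C(OS(=O)(=O)C(F)(F)F)CCC=C(C)C | intermediate
3 | neryl acetate | CC(=O)OC/C=C(C)\CCC=C(C)C | starting material
4 | (2Z)-3-methyl-6-oxohex-2-en-1-yl acetate | CC(=O)OC/C=C(C)\CCC=O | intermediate
5 | (2Z)-6-hydroxy-3,11-dimethyl-7-methylidenedodeca-2,10-dien-1-yl acetate (racemic, not isolated) | CC(=O)OC/C=C(C)\CCC(O)C(=C)CCC=C(C)C | intermediate
6 | (2Z)-3,11-dimethyl-7-methylidenedodeca-2,10-diene-1,6-diol (racemic) | OC/C=C(C)\CCC(O)C(=C)CCC=C(C)C | intermediate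
7 | (2Z)-3,11-dimethyl-7-methylidene-6-oxododeca-2,10-dienal | O=C/C=C(C)\CCC(=O)C(=C)CCC=C(C)C | intermediate
8 | (2Z,6E)-3,7,11-trimethyl-6-[(triethylsilyl)oxy]dodeca-2,6,10-trienal | O=C/C=C(C)\CC/C(O[Si](CC)(CC)CC)=C(C)\CCC=C(C)C | intermediate
9 | (2R,3R)-2,5-dimethyl-2-(4-methylpent-3-en-1-yl)-3-[(triethylsilyl)oxy]cyclohept-4-en-1-one (not isolated) | CC[Si](CC)(CC)O[C@@H]1C=C(C)CCC(=O)[C@]1(C)CCC=C(C)C | intermediate
10 | (3R,3aS,8R,8aR)-6,8a-dimethyl-3-(prop-1-en-2-yl)-8-[(triethylsilyl)oxy]-2,3,4,5,8,8a-hexahydroazulen-3a(1H)-ol (in the flask as its aluminium alkoxide, not isolated) | CC[Si](CC)(CC)O[C@@H]1C=C(C)CC[C@]2(O)[C@@H](C(C)=C)CC[C@]12C | intermediate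
11 | (3R,3aS,8R,8aR)-6,8a-dimethyl-3-(prop-1-en-2-yl)-1,2,3,3a,4,5,8,8a-octahydroazulene-3a,8-diol | O[C@@H]1C=C(C)CC[C@]2(O)[C@@H](C(C)=C)CC[C@]12C | intermediate
12 | (3R,3aS,8aS)-3a-hydroxy-6,8a-dimethyl-3-(prop-1-en-2-yl)-2,3,3a,4,5,8a-hexahydroazulen-8(1H)-one | O=C1C=C(C)CC[C@]2(O)[C@@H](C(C)=C)CC[C@]12C | intermediate
13 | (3R,3aS,8aS)-3a-hydroxy-6,8a-dimethyl-3-(propan-2-yl)-2,3,3a,4,5,8a-hexahydroazulen-8(1H)-one | O=C1C=C(C)CC[C@]2(O)[C@@H](C(C)C)CC[C@]12C | intermediate
14 | (3R,3aS,8S,8aR)-6,8a-dimethyl-3-(propan-2-yl)-1,2,3,3a,4,5,8,8a-octahydroazulene-3a,8-diol | O[C@H]1C=C(C)CC[C@]2(O)[C@@H](C(C)C)CC[C@]12C | intermediate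
15 | 4-methoxybenzoyl chloride | COc1ccc(C(Cl)=O)cc1 | starting material
16 | [(3R,3aS,8S,8aR)-3a-hydroxy-6,8a-dimethyl-3-(propan-2-yl)-1,2,3,3a,4,5,8,8a-octahydroazulen-8-yl] 4-methoxybenzoate | COc1ccc(C(=O)O[C@H]2C=C(C)CC[C@]3(O)[C@@H](C(C)C)CC[C@]23C)cc1 | target

**Step count**
Total steps: 10. Longest linear sequence: 9 (3 → 4 → 6 → 7 → 8 → 11 → 12 → 13 → 14 → 16).

**Three steps most likely to fail**

Step 6 (one-flask asymmetric aldol/ene bicyclisation). The risks are Z→E isomerisation of the activated enal, protodesilylation of the enol silane, a non-chair transition state that would erode the enantiomeric excess, and a sluggish ketone-ene closure. The fallback gives up catalyst control and resolves instead; it sets out from 8 and comes back at 11. Treating 8 with Me2AlCl alone (3 equiv, CH2Cl2, −78 → 0 °C) runs the same two ring closures without a chiral catalyst and gives racemic (3R*,3aS*,8R*,8aR*)-6,8a-dimethyl-3-(prop-1-en-2-yl)-1,2,3,3a,4,5,8,8a-octahydroazulene-3a,8-diol F1. Acylation of its secondary alcohol with (1S)-camphanic chloride and DMAP gives two diastereomeric esters, the wanted (3R,3aS,8R,8aR)-8-O-camphanate F2 and the (3S,3aR,8S,8aS)-8-O-camphanate F3, which are separated by chromatography or crystallisation. Methanolysis of the wanted ester (K2CO3, MeOH) returns 11.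

Step 5 (hydrosilylation of the vinyl ketone next to a free enal). The risks are 1,2- or 1,4-reduction of the enal and a premature, uncontrolled aldol of the rhodium enolate. The fallback keeps C1 as its acetate until the enol silane is in place; it sets out from 4 and comes back at 8. The coupling of step 3 is run without the methanolysis and hydroxy acetate 5 is isolated. Dess–Martin oxidation gives (2Z)-3,11-dimethyl-7-methylidene-6-oxododeca-2,10-dien-1-yl acetate F4. The same Rh/Et3SiH hydrosilylation, now with no aldehyde in the molecule, gives (2Z,6E)-3,7,11-trimethyl-6-[(triethylsilyl)oxy]dodeca-2,6,10-trien-1-yl acetate F5. DIBAL-H at −78 °C removes the acetate to give (2Z,6E)-3,7,11-trimethyl-6-[(triethylsilyl)oxy]dodeca-2,6,10-trien-1-ol F6, and MnO2 oxidation of this allylic alcohol gives 8.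

Step 9 (facial selectivity of the enone reduction). The risk is that the tertiary alcohol chelates poorly and the C8 epimer forms. The fallback replaces kinetic hydride delivery by thermodynamic control; it sets out from 13 and comes back at 14. Al(OiPr)3 with isopropanol and a trace of acetone in toluene at 80 °C sets up reversible Meerwein–Ponndorf–Verley/Oppenauer hydride transfer at C8. The equilibrium drains to the cis-1,3-diol, which alone can sit as a cyclic aluminium diolate, so 14 is obtained without any new isolated compound.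

**Further compounds**
F1 | step 6 | racemic (3R*,3aS*,8R*,8aR*)-6,8a-dimethyl-3-(prop-1-en-2-yl)-1,2,3,3a,4,5,8,8a-octahydroazulene-3a,8-diol (both enantiomers written) | O[C@@H]1C=C(C)CC[C@]2(O)[C@@H](C(C)=C)CC[C@]12C.O[C@H]1C=C(C)CC[C@@]2(O)[C@H](C(C)=C)CC[C@@]12C
F2 | step 6 | (3R,3aS,8R,8aR)-3a-hydroxy-6,8a-dimethyl-3-(prop-1-en-2-yl)-1,2,3,3a,4,5,8,8a-octahydroazulen-8-yl (1S,4R)-4,7,7-trimethyl-3-oxo-2-oxabicyclo[2.2.1]heptane-1-carboxylate | CC1(C)[C@@]2(C)CC[C@@]1(OC2=O)C(=O)O[C@@H]3C=C(C)CC[C@]4(O)[C@@H](C(C)=C)CC[C@]34C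
F3 | step 6 | (3S,3aR,8S,8aS)-3a-hydroxy-6,8a-dimethyl-3-(prop-1-en-2-yl)-1,2,3,3a,4,5,8,8a-octahydroazulen-8-yl (1S,4R)-4,7,7-trimethyl-3-oxo-2-oxabicyclo[2.2.1]heptane-1-carboxylate | CC1(C)[C@@]2(C)CC[C@@]1(OC2=O)C(=O)O[C@H]3C=C(C)CC[C@@]4(O)[C@H](C(C)=C)CC[C@@]34C
F4 | step 5 | (2Z)-3,11-dimethyl-7-methylidene-6-oxododeca-2,10-dien-1-yl acetate | CC(=O)OC/C=C(C)\CCC(=O)C(=C)CCC=C(C)C
F5 | step 5 | (2Z,6E)-3,7,11-trimethyl-6-[(triethylsilyl)oxy]dodeca-2,6,10-trien-1-yl acetate | CC(=O)OC/C=C(C)\CC/C(O[Si](CC)(CC)CC)=C(C)\CCC=C(C)C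
F6 | step 5 | (2Z,6E)-3,7,11-trimethyl-6-[(triethylsilyl)oxy]dodeca-2,6,10-trien-1-ol | OC/C=C(C)\CC/C(O[Si](CC)(CC)CC)=C(C)\CCC=C(C)C
F0 | step 9 | none | none
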